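**Assumption:** oct-1-yn-3-ol (8) is carried as the racemate because its carbinol carbon becomes the sp2 C15 ketone carbon. Prostaglandin numbering (C1–C20) is used for positions in the later intermediates.

## Retrosynthetic overview

1. 25 ⇐ 24 (acid removal of the C11 TBS ether and the C15 dioxolane) ⇐ 23 (ester hydrolysis) ⇐ 22 (cis-semihydrogenation of the C5–C6 alkyne) ⇐ 21 (C9 ketone to 9α-OH).
2. 21 ⇐ one-pot three-component coupling of enone 5 (ring, C8–C12), alkenyl iodide 12 (C13–C20, ketone masked) and propargylic iodide 17 (C1–C7); C12–C13 forms first, then C8–C7.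
3. 5 ⇐ enzymatic desymmetrization of meso diol 1. 12 ⇐ hexanal + ethynyl Grignard, oxidation, ketalization, hydrozirconation/iodination. 17 ⇐ hex-5-ynoic acid + formaldehyde.
4. Rings: the cyclopentane is bought intact as 1. The only ring made is the temporary dioxolane (step 7), opened in the last step.

## Route

**Fragment A (ring): steps 1–4**

Step 1
Reactants: 1 cis-cyclopent-4-ene-1,3-diol (meso)
Product: 2 (1S,4R)-4-hydroxycyclopent-2-en-1-yl acetate
Conditions: pancreatin (porcine pancreatic lipase), vinyl acetate, Et3N, THF, rt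
Reagents that add atoms: vinyl acetate, CC(=O)OC=C
Why: Lipase-catalysed irreversible transesterification (enzymatic desymmetrization of a meso diol) acylates only the hydroxyl on the S carbon, so the free carbinol carbon (future C11) is R and both stereocenters are fixed at once.

Step 2
Reactants: 2 (1S,4R)-4-hydroxycyclopent-2-en-1-yl acetate
Product: 3 (1S,4R)-4-(tert-butyldimethylsilyloxy)cyclopent-2-en-1-yl acetate
Conditions: TBSCl, imidazole, DMF, rt
Reagents that add atoms: tert-butyldimethylsilyl chloride, CC(C)(C)[Si](C)(C)Cl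
Why: Standard silyl ether formation on the only free hydroxyl; no stereocenter is touched.

Step 3
Reactants: 3 (1S,4R)-4-(tert-butyldimethylsilyloxy)cyclopent-2-en-1-yl acetate
Product: 4 (1S,4R)-4-(tert-butyldimethylsilyloxy)cyclopent-2-en-1-ol
Conditions: K2CO3 (cat.), MeOH, 0 °C to rt
Reagents that add atoms: none
Why: Base-catalysed methanolysis (transesterification) removes the acetate by acyl–oxygen cleavage, with retention at carbon, and the TBS ether is inert.

Step 4
Reactants: 4 (1S,4R)-4-(tert-butyldimethylsilyloxy)cyclopent-2-en-1-ol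
Product: 5 (R)-4-(tert-butyldimethylsilyloxy)cyclopent-2-en-1-one
Conditions: activated MnO2 (excess), CH2Cl2, rt
Reagents that add atoms: none
Why: Allylic alcohol oxidation with MnO2 under neutral conditions gives the enone without eliminating the silyloxy group; the R center (future C11) is untouched.

**Fragment B (C13–C20): steps 5–8**

Step 5
Reactants: 6 hexanal; 7 ethynylmagnesium bromide
Product: 8 rac-oct-1-yn-3-ol
Conditions: THF, 0 °C to rt; cold 1 M HCl
Reagents that add atoms: none
Why: Grignard 1,2-addition of the acetylide to the aldehyde; the new carbinol center is racemic and is erased in step 6.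

Step 6
Reactants: 8 rac-oct-1-yn-3-ol
Product: 9 oct-1-yn-3-one
Conditions: CrO3, H2SO4, H2O/acetone, 0 °C
Reagents that add atoms: none
Why: Chromic acid (Jones) oxidation of a secondary propargylic alcohol to the ynone.

Step 7
Reactants: 9 oct-1-yn-3-one
Product: 10 2-ethynyl-2-pentyl-1,3-dioxolane
Conditions: (TMSOCH2)2, TMSOTf (cat.), CH2Cl2, −78 to −20 °C; pyridine quench
Reagents that add atoms: 1,2-bis(trimethylsilyloxy)ethane, C[Si](C)(C)OCCO[Si](C)(C)C
Why: Noyori ketalization by silyl transfer is aprotic and cold, so the dioxolane forms without a free alcohol adding to the ynone β-carbon.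

Step 8
Reactants: 10 2-ethynyl-2-pentyl-1,3-dioxolane
Product: 12 2-[(E)-2-iodoethenyl]-2-pentyl-1,3-dioxolane, via alkenylzirconocene chloride 11 (not isolated)
Conditions: Cp2Zr(H)Cl, THF, rt; I2, 0 °C
Reagents that add atoms: iodine, II
Why: Hydrozirconation–iodination: syn addition of Zr–H puts zirconium on the unhindered terminus and iodinolysis goes with retention, fixing the 13E geometry.

**Fragment C (C1–C7): steps 9–11**

Step 9
Reactants: 13 hex-5-ynoic acid
Product: 15 7-hydroxyhept-5-ynoic acid, via dilithium acetylide carboxylate 14 (not isolated)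
Conditions: n-BuLi (2.1 equiv), THF, −78 to 0 °C; (CH2O)n, 0 °C to rt; 1 M HCl
Reagents that add atoms: paraformaldehyde (reacts as formaldehyde), C=O
Why: Acetylide addition to formaldehyde through the carboxylate–acetylide dianion; the carboxylate salt protects the acid.

Step 10
Reactants: 15 7-hydroxyhept-5-ynoic acid
Product: 16 methyl 7-hydroxyhept-5-ynoate
Conditions: MeOH (solvent), H2SO4 (cat.), rt to 50 °C
Reagents that add atoms: methanol, CO
Why: Fischer esterification in excess methanol; the primary propargylic alcohol is unaffected.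

Step 11
Reactants: 16 methyl 7-hydroxyhept-5-ynoate
Product: 17 methyl 7-iodohept-5-ynoate
Conditions: PPh3, I2, imidazole, CH2Cl2, 0 °C, dark
Reagents that add atoms: iodine, II
Why: Appel-type iodination, SN2 displacement of the oxyphosphonium by iodide at the primary propargylic carbon.

**Coupling and end game: steps 12–16**

Step 12
Reactants: 12 2-[(E)-2-iodoethenyl]-2-pentyl-1,3-dioxolane; 5 (R)-4-(tert-butyldimethylsilyloxy)cyclopent-2-en-1-one; 17 methyl 7-iodohept-5-ynoate
Product: 21 methyl 7-[(1R,2R,3R)-3-(tert-butyldimethylsilyloxy)-5-oxo-2-[(E)-2-(2-pentyl-1,3-dioxolan-2-yl)ethenyl]cyclopentyl]hept-5-ynoate, via alkenyllithium 18 (not isolated), via lithium alkenyldimethylzincate 19 (not isolated), via zinc enolate 20 (not isolated)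
Conditions: 12, t-BuLi (2 equiv), Et2O, −78 °C; Me2Zn (1 equiv), THF, −78 °C; 5, −78 °C, 1 h; HMPA, then 17 (excess), −78 to −40 °C; aq. NH4Cl
Reagents that add atoms: none
Why: Noyori three-component coupling: the alkenyl group of the zincate adds 1,4 anti to the C11 silyloxy group (sets C12, R), and the regiodefined, weakly basic zinc enolate is C-alkylated by the propargylic iodide anti to the new C12 substituent (sets C8, R).

Step 13
Reactants: 21 (ketone from step 12)
Product: 22 methyl 7-[(1R,2R,3R,5S)-3-(tert-butyldimethylsilyloxy)-5-hydroxy-2-[(E)-2-(2-pentyl-1,3-dioxolan-2-yl)ethenyl]cyclopentyl]hept-5-ynoate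
Conditions: Li[HB(s-Bu)3], THF, −78 °C; aq. NH4Cl
Reagents that add atoms: none
Why: Hindered hydride reduction: the bulky trialkylborohydride attacks the C9 ketone from the face opposite the adjacent C8 chain, giving the 9α (S) alcohol cis to that chain; the ester is inert at −78 °C.

Step 14
Reactants: 22 (alkynyl alcohol from step 13)
Product: 23 methyl (Z)-7-[(1R,2R,3R,5S)-3-(tert-butyldimethylsilyloxy)-5-hydroxy-2-[(E)-2-(2-pentyl-1,3-dioxolan-2-yl)ethenyl]cyclopentyl]hept-5-enoate
Conditions: H2 (1 atm), Pd/CaCO3 poisoned with Pb(OAc)2, quinoline, EtOAc, rt, stopped at 1 equiv H2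
Reagents that add atoms: none
Why: Lindlar-type semi-hydrogenation adds H2 syn to the alkyne on poisoned Pd, giving the 5Z alkene; the disubstituted 13E alkene is not reduced.

Step 15
Reactants: 23 (methyl ester from step 14)
Product: 24 (Z)-7-[(1R,2R,3R,5S)-3-(tert-butyldimethylsilyloxy)-5-hydroxy-2-[(E)-2-(2-pentyl-1,3-dioxolan-2-yl)ethenyl]cyclopentyl]hept-5-enoic acid
Conditions: LiOH, THF/MeOH/H2O, 0 °C to rt; 1 M HCl to pH 4 at 0 °C
Reagents that add atoms: lithium hydroxide, [Li+].[OH-]
Why: Saponification of the methyl ester while the enone is still masked as the base-stable dioxolane, so base never meets the 15-keto enone.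

Step 16
Reactants: 24 (protected acid from step 15)
Product: 25 15-keto-PGF2α, (Z)-7-[(1R,2R,3R,5S)-3,5-dihydroxy-2-[(E)-3-oxooct-1-enyl]cyclopentyl]hept-5-enoic acid
Conditions: 1 M aq. HCl/THF (1:4), rt
Reagents that add atoms: water, O
Why: Acid-catalysed hydrolysis cleaves the allylic dioxolane (to the conjugated enone) and the secondary TBS ether in one pot; the F-type ring has no β-hydroxy ketone and tolerates dilute acid, and no stereocenter is epimerizable.

## Compound list

1 | cis-cyclopent-4-ene-1,3-diol (meso) | O[C@H]1C=C[C@@H](O)C1 | starting material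
2 | (1S,4R)-4-hydroxycyclopent-2-en-1-yl acetate | O[C@H]1C=C[C@@H](OC(C)=O)C1 | intermediate
3 | (1S,4R)-4-(tert-butyldimethylsilyloxy)cyclopent-2-en-1-yl acetate | CC(C)(C)[Si](C)(C)O[C@H]1C=C[C@@H](OC(C)=O)C1 | intermediate
4 | (1S,4R)-4-(tert-butyldimethylsilyloxy)cyclopent-2-en-1-ol | CC(C)(C)[Si](C)(C)O[C@H]1C=C[C@@H](O)C1 | intermediate
5 | (R)-4-(tert-butyldimethylsilyloxy)cyclopent-2-en-1-one | CC(C)(C)[Si](C)(C)O[C@H]1C=CC(=O)C1 | intermediate
6 | hexanal | CCCCCC=O | starting material
7 | ethynylmagnesium bromide | C#C[Mg]Br | starting material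
8 | rac-oct-1-yn-3-ol | CCCCCC(O)C#C | intermediate
9 | oct-1-yn-3-one | CCCCCC(=O)C#C | intermediate
10 | 2-ethynyl-2-pentyl-1,3-dioxolane | CCCCCC1(C#C)OCCO1 | intermediate
11 | chlorobis(cyclopentadienyl)[(E)-2-(2-pentyl-1,3-dioxolan-2-yl)ethenyl]zirconium (cyclopentadienyl rings drawn σ-bonded) | CCCCCC1(OCCO1)/C=C/[Zr](Cl)(C1C=CC=C1)C1C=CC=C1 | intermediate (not isolated)
12 | 2-[(E)-2-iodoethenyl]-2-pentyl-1,3-dioxolane | CCCCCC1(OCCO1)/C=C/I | intermediate
13 | hex-5-ynoic acid | C#CCCCC(=O)O | starting material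
14 | dilithium salt of hex-5-ynoic acid (lithium carboxylate, lithium acetylide) | [Li]C#CCCCC(=O)O[Li] | intermediate (not isolated)
15 | 7-hydroxyhept-5-ynoic acid | OCC#CCCCC(=O)O | intermediate
16 | methyl 7-hydroxyhept-5-ynoate | COC(=O)CCCC#CCO | intermediate
17 | methyl 7-iodohept-5-ynoate | COC(=O)CCCC#CCI | intermediate
18 | [(E)-2-(2-pentyl-1,3-dioxolan-2-yl)ethenyl]lithium | CCCCCC1(OCCO1)/C=C/[Li] | intermediate (not isolated)
19 | lithium dimethyl[(E)-2-(2-pentyl-1,3-dioxolan-2-yl)ethenyl]zincate | [Li+].CCCCCC1(OCCO1)/C=C/[Zn-](C)C | intermediate (not isolated)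
20 | lithium dimethylzincate enolate (C8=C9) of trans-4-(tert-butyldimethylsilyloxy)-3-[(E)-2-(2-pentyl-1,3-dioxolan-2-yl)ethenyl]cyclopentanone | [Li+].CCCCCC1(OCCO1)/C=C/[C@@H]2C=C(O[Zn-](C)C)C[C@H]2O[Si](C)(C)C(C)(C)C | intermediate (not isolated)
21 | methyl 7-[(1R,2R,3R)-3-(tert-butyldimethylsilyloxy)-5-oxo-2-[(E)-2-(2-pentyl-1,3-dioxolan-2-yl)ethenyl]cyclopentyl]hept-5-ynoate | CCCCCC1(OCCO1)/C=C/[C@@H]2[C@@H](CC#CCCCC(=O)OC)C(=O)C[C@H]2O[Si](C)(C)C(C)(C)C | intermediate
22 | methyl 7-[(1R,2R,3R,5S)-3-(tert-butyldimethylsilyloxy)-5-hydroxy-2-[(E)-2-(2-pentyl-1,3-dioxolan-2-yl)ethenyl]cyclopentyl]hept-5-ynoate | CCCCCC1(OCCO1)/C=C/[C@@H]2[C@@H](CC#CCCCC(=O)OC)[C@@H](O)C[C@H]2O[Si](C)(C)C(C)(C)C | intermediate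
23 | methyl (Z)-7-[(1R,2R,3R,5S)-3-(tert-butyldimethylsilyloxy)-5-hydroxy-2-[(E)-2-(2-pentyl-1,3-dioxolan-2-yl)ethenyl]cyclopentyl]hept-5-enoate | CCCCCC1(OCCO1)/C=C/[C@@H]2[C@@H](C/C=C\CCCC(=O)OC)[C@@H](O)C[C@H]2O[Si](C)(C)C(C)(C)C | intermediate
24 | (Z)-7-[(1R,2R,3R,5S)-3-(tert-butyldimethylsilyloxy)-5-hydroxy-2-[(E)-2-(2-pentyl-1,3-dioxolan-2-yl)ethenyl]cyclopentyl]hept-5-enoic acid | CCCCCC1(OCCO1)/C=C/[C@@H]2[C@@H](C/C=C\CCCC(=O)O)[C@@H](O)C[C@H]2O[Si](C)(C)C(C)(C)C | intermediate
25 | 15-keto-PGF2α, (Z)-7-[(1R,2R,3R,5S)-3,5-dihydroxy-2-[(E)-3-oxooct-1-enyl]cyclopentyl]hept-5-enoic acid | CCCCCC(=O)/C=C/[C@@H]1[C@@H](C/C=C\CCCC(=O)O)[C@@H](O)C[C@H]1O | target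

## Step count and risks

Total step count: 16 (fragment A 4, fragment B 4, fragment C 3, coupling 1, end game 4).
Longest linear sequence: 9 steps (steps 1–4 or steps 5–8, then steps 12–16).

**Steps most likely to fail**

Step 12 (three-component coupling). The enolate alkylation can lose out to proton transfer, to β-elimination of the C11 silyloxy group, or to unreacted enolate. The fallback replaces the alkyl halide by an aldehyde; it sets out from 16 (with 12 and 5 through enolate 20) and comes back at 21. Alcohol 16 is oxidized with MnO2 in CH2Cl2 to methyl 7-oxohept-5-ynoate F1. Enolate 20, generated as in step 12, is trapped at −78 °C with F1 to give the aldol adduct methyl 7-[(1S,2R,3R)-3-(tert-butyldimethylsilyloxy)-5-oxo-2-[(E)-2-(2-pentyl-1,3-dioxolan-2-yl)ethenyl]cyclopentyl]-7-hydroxyhept-5-ynoate F2 (C7 epimers; the ring C1 descriptor changes only through priority). Phenyl chlorothionoformate with DMAP and pyridine converts it into the corresponding 7-O-(phenoxythiocarbonyl) derivative F3. Barton–McCombie deoxygenation (Bu3SnH, AIBN, toluene, 80 °C) then removes the C7 oxygen and delivers 21.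

Step 7 (ketalization of the terminal ynone). Ynone 9 may polymerize or take up the glycol at C1 instead of forming the ketal. The fallback masks the alkyne terminus with silicon; it sets out from 6 and comes back at 10. Commercial lithium (trimethylsilyl)acetylide is added to hexanal 6 to give rac-1-(trimethylsilyl)oct-1-yn-3-ol F4. Oxidation (CrO3, H2SO4, acetone) gives 1-(trimethylsilyl)oct-1-yn-3-one F5, a much weaker Michael acceptor. Ketalization under the silyl-transfer conditions of step 7 gives trimethyl[(2-pentyl-1,3-dioxolan-2-yl)ethynyl]silane F6, and K2CO3 in MeOH removes the C-silyl group to return 10.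

Step 14 (semi-hydrogenation on the full skeleton). Over-reduction, Z/E isomerization or partial reduction of the 13E alkene would be hard to separate at this stage. The fallback installs the Z alkene on the small fragment; it sets out from 16 and comes back at 23, bypassing 17, 21 and 22. Alcohol 16 is semi-hydrogenated (H2, Pd/CaCO3 poisoned with Pb(OAc)2, quinoline) to methyl (Z)-7-hydroxyhept-5-enoate F7 and iodinated (PPh3, I2, imidazole) to methyl (Z)-7-iodohept-5-enoate F8. F8 is used as the electrophile for enolate 20 under the conditions of step 12, giving methyl (Z)-7-[(1R,2R,3R)-3-(tert-butyldimethylsilyloxy)-5-oxo-2-[(E)-2-(2-pentyl-1,3-dioxolan-2-yl)ethenyl]cyclopentyl]hept-5-enoate F9. Reduction with Li[HB(s-Bu)3] at −78 °C then gives 23.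

## Further compounds

F1 | step 12 | methyl 7-oxohept-5-ynoate | COC(=O)CCCC#CC=O
F2 | step 12 | methyl 7-[(1S,2R,3R)-3-(tert-butyldimethylsilyloxy)-5-oxo-2-[(E)-2-(2-pentyl-1,3-dioxolan-2-yl)ethenyl]cyclopentyl]-7-hydroxyhept-5-ynoate (C7 epimers) | CCCCCC1(OCCO1)/C=C/[C@@H]2[C@@H](C(O)C#CCCCC(=O)OC)C(=O)C[C@H]2O[Si](C)(C)C(C)(C)C
F3 | step 12 | methyl 7-[(1S,2R,3R)-3-(tert-butyldimethylsilyloxy)-5-oxo-2-[(E)-2-(2-pentyl-1,3-dioxolan-2-yl)ethenyl]cyclopentyl]-7-(phenoxythiocarbonyloxy)hept-5-ynoate (C7 epimers) | CCCCCC1(OCCO1)/C=C/[C@@H]2[C@@H](C(OC(=S)Oc3ccccc3)C#CCCCC(=O)OC)C(=O)C[C@H]2O[Si](C)(C)C(C)(C)C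
F4 | step 7 | rac-1-(trimethylsilyl)oct-1-yn-3-ol | CCCCCC(O)C#C[Si](C)(C)C
F5 | step 7 | 1-(trimethylsilyl)oct-1-yn-3-one | CCCCCC(=O)C#C[Si](C)(C)C
F6 | step 7 | trimethyl[(2-pentyl-1,3-dioxolan-2-yl)ethynyl]silane | CCCCCC1(OCCO1)C#C[Si](C)(C)C
F7 | step 14 | methyl (Z)-7-hydroxyhept-5-enoate | COC(=O)CCC/C=C\CO
F8 | step 14 | methyl (Z)-7-iodohept-5-enoate | COC(=O)CCC/C=C\CI
F9 | step 14 | methyl (Z)-7-[(1R,2R,3R)-3-(tert-butyldimethylsilyloxy)-5-oxo-2-[(E)-2-(2-pentyl-1,3-dioxolan-2-yl)ethenyl]cyclopentyl]hept-5-enoate | CCCCCC1(OCCO1)/C=C/[C@@H]2[C@@H](C/C=C\CCCC(=O)OC)C(=O)C[C@H]2O[Si](C)(C)C(C)(C)C
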